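**Plan**
1. Retrosynthetic cuts: the C15–O palmitate; C14–C15 and C13–C16 (methylalumination of a C13≡C14 alkyne, then CH2O); C9–H with the C8=C17 alkene (Pd/formate reduction of a C9 allylic carbonate); C9–C11 (butynyl metal + C9 ketone) and C8=C17 (α-methylenation).
2. Ring A is opened by reversing a 1,2-shift: the C3–C4 bond is cut and C19 returns into the ring as C3–C19, which gives a seven-membered C4/C19 epoxide; then C4=C19 (ring-closing metathesis), C10–C1 (enolate alkylation) and C5–C4 (conjugate addition) are cut.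
3. Forward order: ring B is the starting cyclohexenone; the seven-membered ring C10–C1–C2–C3–C19–C4–C5 is closed on it; its β-epoxide contracts to ring A; the side chain is then joined at C9 and finished.
4. Enabling feature: C4 is a quaternary ring-A carbon bearing a methyl (C18) and a one-carbon oxidised substituent (C19), next to C3. With C19 as a ring CH between C3 and C4, the epoxide ionises at the tertiary, methyl-bearing C4 and the C3–C19 bond shifts to C4; this makes ring A, the quaternary centre and the C19 carbonyl in one event.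
5. Stereochemistry: C5 from a ligand-controlled conjugate addition; C10 by alkylation anti to the C5 substituent; C4 from the epoxide face by stereospecific anti migration; C9 by hydride delivery to the α face; 13E by syn-methylalumination.

Key step: step 5

Remark: labdane numbering is used for positions (ring A = C1–C5, C10; ring B = C5–C10; C17 = exocyclic CH2; C18 = 4-methyl; C19 = ester carbon; C20 = 10-methyl); β is the face of C20; reagents that deliver carbon to a product are numbered as reactants.

**Step 1**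
Reactants: 1 2-methylcyclohex-2-en-1-one; 2 isopropenylmagnesium bromide; 3 chlorotrimethylsilane
Product: 5 trimethyl{[(3S)-2-methyl-3-(prop-1-en-2-yl)cyclohex-1-en-1-yl]oxy}silane, via bromomagnesium enolate 4 (not isolated)
Conditions: CuBr·SMe2 (5 mol %), chiral NHC ligand (enantiomer giving 3S), Et2O, −30 °C; then TMSCl, Et3N, −30 → 0 °C
Reagents that add atoms: isopropenylmagnesium bromide (2), CC(=C)[Mg]Br; chlorotrimethylsilane (3), C[Si](C)(C)Cl
Why: Copper-catalysed asymmetric conjugate addition of a Grignard reagent to an α-substituted cyclic enone with O-silylation of the regiodefined enolate is a known reaction type, in which the chiral copper complex selects the enone face and so sets C5, while the silyl enol ether stores the tetrasubstituted enolate.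

**Step 2**
Reactants: 5 trimethyl{[(3S)-2-methyl-3-(prop-1-en-2-yl)cyclohex-1-en-1-yl]oxy}silane; 6 5-iodopent-1-ene
Product: 8 (2S,3S)-2-methyl-2-(pent-4-en-1-yl)-3-(prop-1-en-2-yl)cyclohexan-1-one, via lithium enolate 7 (not isolated)
Conditions: MeLi, THF, 0 °C; then 6, DMPU, −78 → 0 °C
Reagents that add atoms: 5-iodopent-1-ene (6), C=CCCCI
Why: Cleavage of the silyl enol ether by MeLi regenerates the tetrasubstituted lithium enolate regiospecifically, and its SN2 alkylation occurs anti to the neighbouring isopropenyl group, which sets the quaternary C10 with the methyl cis to the C5 substituent (the later trans ring fusion).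

**Step 3**
Reactants: 8 (2S,3S)-2-methyl-2-(pent-4-en-1-yl)-3-(prop-1-en-2-yl)cyclohexan-1-one
Product: 9 (4aS,9aS)-5,9a-dimethyl-2,3,4,4a,7,8,9,9a-octahydro-1H-benzo[7]annulen-1-one
Conditions: Grubbs II (5 mol %), CH2Cl2 (5 mM), 40 °C
Reagents that add atoms: none
Why: Ring-closing metathesis of the monosubstituted and the 1,1-disubstituted alkene, held trans-diequatorial on the cyclohexanone, should close the trans-fused cycloheptene with the trisubstituted C4=C19 double bond and release ethene, without forming a stereocentre.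

**Step 4**
Reactants: 9 (4aS,9aS)-5,9a-dimethyl-2,3,4,4a,7,8,9,9a-octahydro-1H-benzo[7]annulen-1-one
Product: 11 (4aR,5R,6S,9aS)-5,6-epoxy-5,9a-dimethyldecahydro-1H-benzo[7]annulen-1-one, via bromohydrin 10 (not isolated)
Conditions: NBS, THF/H2O, 0 °C; then K2CO3, MeOH, rt
Reagents that add atoms: water, O
Why: Bromohydrin formation and base-induced closure place the epoxide oxygen on the face opposite to that of a direct peracid epoxidation, because the bromonium ion should form on the less hindered α face (anti to C20), water opens it anti at the tertiary C4 from the β face, and the alkoxide then displaces the C19 bromide with inversion to give the β-epoxide that the next step needs.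

**Step 5**
Reactants: 11 (4aR,5R,6S,9aS)-5,6-epoxy-5,9a-dimethyldecahydro-1H-benzo[7]annulen-1-one
Product: 12 (1S,4aS,8aS)-1,4a-dimethyl-5-oxodecahydronaphthalene-1-carbaldehyde
Conditions: methylaluminium bis(4-bromo-2,6-di-tert-butylphenoxide) (MABR, 2.2 equiv), CH2Cl2, −78 → −20 °C
Reagents that add atoms: none
Why: The bulky aluminium Lewis acid binds the epoxide oxygen, the C4–O bond ionises toward the tertiary, methyl-stabilised C4, and the ring bond C3–C19 shifts from C19 to C4 anti to the departing oxygen while C19 becomes the carbonyl carbon, so the seven-membered ring C10–C1–C2–C3–C19–C4–C5 contracts to ring A and C19 is extruded as the formyl group. The closest known reaction type is the Meinwald (semipinacol) rearrangement of trisubstituted epoxides to α-quaternary aldehydes under bulky aluminium aryloxides, which is known for 1-methylcycloalkene oxides with ring contraction. Ring A closes by a suprafacial 1,2-alkyl shift (the C3–C4 bond forms as the C3–C19 bond breaks), not by a cyclisation, so no ring-closure rule applies. The only new stereocentre, C4, is controlled by the epoxide configuration: with oxygen on the β face, C3 enters on the α face with inversion at C4, which leaves C18 α (equatorial) and the formyl group β (axial, cis to C20), while C5 and C10 are untouched. The selectivity needed is ring-bond shift over 1,2-hydride shift from C19 (which would give the cycloheptanone); the bulky aluminium phenoxide is expected to favour the conformer in which the C3–C19 bond, not the C19–H bond, is aligned with the breaking C4–O bond, and the flexible seven-membered ring can reach this alignment.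

**Step 6**
Reactants: 12 (1S,4aS,8aS)-1,4a-dimethyl-5-oxodecahydronaphthalene-1-carbaldehyde
Product: 13 (1S,4aS,8aR)-1,4a-dimethyl-5-oxodecahydronaphthalene-1-carboxylic acid
Conditions: NaClO2, NaH2PO4, 2-methylbut-2-ene, t-BuOH/H2O, rt
Reagents that add atoms: sodium chlorite, [Na+].[O-]Cl=O
Why: Pinnick (chlorite) oxidation converts the hindered, non-enolisable aldehyde into the acid without touching the ketone or any stereocentre.

**Step 7**
Reactants: 13 (1S,4aS,8aR)-1,4a-dimethyl-5-oxodecahydronaphthalene-1-carboxylic acid; 14 iodomethane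
Product: 15 methyl (1S,4aS,8aR)-1,4a-dimethyl-5-oxodecahydronaphthalene-1-carboxylate
Conditions: MeI, K2CO3, DMF, rt
Reagents that add atoms: iodomethane (14), CI
Why: SN2 O-alkylation of the carboxylate is the standard esterification of hindered tertiary acids and is too mild to C-methylate the ketone.

**Step 8**
Reactants: 15 methyl (1S,4aS,8aR)-1,4a-dimethyl-5-oxodecahydronaphthalene-1-carboxylate; 16 paraformaldehyde
Product: 17 methyl (1S,4aS,8aR)-1,4a-dimethyl-6-methylidene-5-oxodecahydronaphthalene-1-carboxylate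
Conditions: (CH2O)n, i-Pr2NH·TFA, TFA (10 mol %), THF, reflux
Reagents that add atoms: paraformaldehyde (16), C=O
Why: Mannich-type α-methylenation (condensation with formaldehyde, then elimination) can only occur at C8, the sole enolisable position of the C9 ketone, and installs C17.

**Step 9**
Reactants: 17 methyl (1S,4aS,8aR)-1,4a-dimethyl-6-methylidene-5-oxodecahydronaphthalene-1-carboxylate; 18 (4-bromobut-1-yn-1-yl)trimethylsilane; 19 methyl chloroformate
Product: 22 methyl (1S,4aS,5S,8aR)-5-[(methoxycarbonyl)oxy]-1,4a-dimethyl-6-methylidene-5-[4-(trimethylsilyl)but-3-yn-1-yl]decahydronaphthalene-1-carboxylate, via Grignard reagent 20 (not isolated), via bromomagnesium alkoxide 21 (not isolated)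
Conditions: 18, Mg, THF; CeCl3, THF, −78 °C; 17; then ClCO2Me, −78 → 0 °C
Reagents that add atoms: (4-bromobut-1-yn-1-yl)trimethylsilane (18), C[Si](C)(C)C#CCCBr; methyl chloroformate (19), COC(Cl)=O
Why: Organocerium 1,2-addition (Grignard reagent transmetallated to cerium) to the hindered α-methylene ketone followed by O-acylation of the tertiary alkoxide gives the allylic carbonate, with attack expected from the α face (the C9 configuration is erased in step 10) and the pivalate-like C19 ester inert at −78 °C.

**Step 10**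
Reactants: 22 methyl (1S,4aS,5S,8aR)-5-[(methoxycarbonyl)oxy]-1,4a-dimethyl-6-methylidene-5-[4-(trimethylsilyl)but-3-yn-1-yl]decahydronaphthalene-1-carboxylate
Product: 23 methyl (1S,4aR,5S,8aR)-1,4a-dimethyl-6-methylidene-5-[4-(trimethylsilyl)but-3-yn-1-yl]decahydronaphthalene-1-carboxylate
Conditions: Pd(OAc)2 (5 mol %), n-Bu3P (20 mol %), HCO2H, Et3N, THF, 40 °C
Reagents that add atoms: none
Why: Palladium-catalysed formate hydrogenolysis of an allylic carbonate (Tsuji–Trost type) ionises to the π-allyl complex spanning C17–C8–C9 and transfers hydride to the more substituted terminus C9 to leave the exocyclic C8=C17 alkene, with palladium and hence the hydride on the less hindered α face (anti to C20), which sets C9–H α and the side chain β.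

**Step 11**
Reactants: 23 methyl (1S,4aR,5S,8aR)-1,4a-dimethyl-6-methylidene-5-[4-(trimethylsilyl)but-3-yn-1-yl]decahydronaphthalene-1-carboxylate
Product: 24 methyl (1S,4aR,5S,8aR)-5-(but-3-yn-1-yl)-1,4a-dimethyl-6-methylidenedecahydronaphthalene-1-carboxylate
Conditions: K2CO3, MeOH, rt
Reagents that add atoms: none
Why: Base-catalysed methanolysis of the C(sp)–Si bond frees the terminal alkyne, and the methyl ester can only transesterify to itself.

**Step 12**
Reactants: 24 methyl (1S,4aR,5S,8aR)-5-(but-3-yn-1-yl)-1,4a-dimethyl-6-methylidenedecahydronaphthalene-1-carboxylate; 25 trimethylaluminium; 16 paraformaldehyde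
Product: 28 methyl (1S,4aR,5S,8aR)-5-[(3E)-5-hydroxy-3-methylpent-3-en-1-yl]-1,4a-dimethyl-6-methylidenedecahydronaphthalene-1-carboxylate, via alkenylalane 26 (not isolated), via lithium alkenylaluminate 27 (not isolated)
Conditions: Me3Al, Cp2ZrCl2 (25 mol %), H2O (1 equiv), CH2Cl2, −30 → 0 °C; concentrate; n-BuLi, THF, −78 °C; (CH2O)n, → rt
Reagents that add atoms: trimethylaluminium (25), C[Al](C)C; paraformaldehyde (16), C=O
Why: Zirconium-catalysed methylalumination of the terminal alkyne (Negishi carboalumination) adds Me and Al syn with Al at the terminus, and hydroxymethylation of the derived aluminate proceeds with retention, which fixes the 13E allylic alcohol while the pivalate-like ester and the 1,1-disubstituted alkene stay inert.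

**Step 13**
Reactants: 28 methyl (1S,4aR,5S,8aR)-5-[(3E)-5-hydroxy-3-methylpent-3-en-1-yl]-1,4a-dimethyl-6-methylidenedecahydronaphthalene-1-carboxylate; 29 hexadecanoyl chloride
Product: 30 methyl (1S,4aR,5S,8aR)-5-[(3E)-5-(hexadecanoyloxy)-3-methylpent-3-en-1-yl]-1,4a-dimethyl-6-methylidenedecahydronaphthalene-1-carboxylate
Conditions: 29, pyridine, DMAP (cat.), CH2Cl2, 0 °C → rt
Reagents that add atoms: hexadecanoyl chloride (29), CCCCCCCCCCCCCCCC(Cl)=O
Why: DMAP-catalysed acylation of the primary allylic alcohol by the acid chloride gives the palmitate ester without affecting the alkenes or the C19 ester.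

**Compound list**
1 | 2-methylcyclohex-2-en-1-one | CC1=CCCCC1=O | starting material
2 | isopropenylmagnesium bromide | CC(=C)[Mg]Br | starting material
3 | chlorotrimethylsilane | C[Si](C)(C)Cl | starting material
4 | bromomagnesium (3S)-2-methyl-3-(prop-1-en-2-yl)cyclohex-1-en-1-olate | Br[Mg]OC1=C(C)[C@H](C(C)=C)CCC1 | intermediate (not isolated)
5 | trimethyl{[(3S)-2-methyl-3-(prop-1-en-2-yl)cyclohex-1-en-1-yl]oxy}silane | C[Si](C)(C)OC1=C(C)[C@H](C(C)=C)CCC1 | intermediate
6 | 5-iodopent-1-ene | C=CCCCI | starting material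
7 | lithium (3S)-2-methyl-3-(prop-1-en-2-yl)cyclohex-1-en-1-olate | [Li]OC1=C(C)[C@H](C(C)=C)CCC1 | intermediate (not isolated)
8 | (2S,3S)-2-methyl-2-(pent-4-en-1-yl)-3-(prop-1-en-2-yl)cyclohexan-1-one | O=C1CCC[C@@H](C(C)=C)[C@]1(C)CCCC=C | intermediate
9 | (4aS,9aS)-5,9a-dimethyl-2,3,4,4a,7,8,9,9a-octahydro-1H-benzo[7]annulen-1-one | O=C1CCC[C@H]2C(C)=CCCC[C@]12C | intermediate
10 | (4aR,5R,6R,9aS)-6-bromo-5-hydroxy-5,9a-dimethyldecahydro-1H-benzo[7]annulen-1-one | O=C1CCC[C@H]2[C@@](C)(O)[C@H](Br)CCC[C@]12C | intermediate (not isolated)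
11 | (4aR,5R,6S,9aS)-5,6-epoxy-5,9a-dimethyldecahydro-1H-benzo[7]annulen-1-one (β-epoxide) | O=C1CCC[C@H]2[C@@]3(C)O[C@H]3CCC[C@]12C | intermediate
12 | (1S,4aS,8aS)-1,4a-dimethyl-5-oxodecahydronaphthalene-1-carbaldehyde | O=C1CCC[C@@H]2[C@]1(C)CCC[C@]2(C)C=O | intermediate
13 | (1S,4aS,8aR)-1,4a-dimethyl-5-oxodecahydronaphthalene-1-carboxylic acid | O=C1CCC[C@@H]2[C@]1(C)CCC[C@]2(C)C(=O)O | intermediate
14 | iodomethane | CI | starting material
15 | methyl (1S,4aS,8aR)-1,4a-dimethyl-5-oxodecahydronaphthalene-1-carboxylate | O=C1CCC[C@@H]2[C@]1(C)CCC[C@]2(C)C(=O)OC | intermediate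
16 | paraformaldehyde (as formaldehyde) | C=O | starting material
17 | methyl (1S,4aS,8aR)-1,4a-dimethyl-6-methylidene-5-oxodecahydronaphthalene-1-carboxylate | C=C1CC[C@@H]2[C@](C)(CCC[C@]2(C)C(=O)OC)C1=O | intermediate
18 | (4-bromobut-1-yn-1-yl)trimethylsilane | C[Si](C)(C)C#CCCBr | starting material
19 | methyl chloroformate | COC(Cl)=O | starting material
20 | [4-(trimethylsilyl)but-3-yn-1-yl]magnesium bromide | C[Si](C)(C)C#CCC[Mg]Br | intermediate (not isolated)
21 | bromomagnesium alkoxide of the C9 tertiary alcohol (5S) | C=C1CC[C@@H]2[C@](C)(CCC[C@]2(C)C(=O)OC)[C@]1(O[Mg]Br)CCC#C[Si](C)(C)C | intermediate (not isolated)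
22 | methyl (1S,4aS,5S,8aR)-5-[(methoxycarbonyl)oxy]-1,4a-dimethyl-6-methylidene-5-[4-(trimethylsilyl)but-3-yn-1-yl]decahydronaphthalene-1-carboxylate | C=C1CC[C@@H]2[C@](C)(CCC[C@]2(C)C(=O)OC)[C@]1(OC(=O)OC)CCC#C[Si](C)(C)C | intermediate
23 | methyl (1S,4aR,5S,8aR)-1,4a-dimethyl-6-methylidene-5-[4-(trimethylsilyl)but-3-yn-1-yl]decahydronaphthalene-1-carboxylate | C=C1CC[C@@H]2[C@](C)(CCC[C@]2(C)C(=O)OC)[C@H]1CCC#C[Si](C)(C)C | intermediate
24 | methyl (1S,4aR,5S,8aR)-5-(but-3-yn-1-yl)-1,4a-dimethyl-6-methylidenedecahydronaphthalene-1-carboxylate | C=C1CC[C@@H]2[C@](C)(CCC[C@]2(C)C(=O)OC)[C@H]1CCC#C | intermediate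
25 | trimethylaluminium | C[Al](C)C | starting material
26 | (E)-alkenyldimethylalane from 24 (Al at C14, methyl at C13) | C=C1CC[C@@H]2[C@](C)(CCC[C@]2(C)C(=O)OC)[C@H]1CC/C(C)=C/[Al](C)C | intermediate (not isolated)
27 | lithium (E)-alkenyl(butyl)dimethylaluminate | C=C1CC[C@@H]2[C@](C)(CCC[C@]2(C)C(=O)OC)[C@H]1CC/C(C)=C/[Al-](C)(C)CCCC.[Li+] | intermediate (not isolated)
28 | methyl (1S,4aR,5S,8aR)-5-[(3E)-5-hydroxy-3-methylpent-3-en-1-yl]-1,4a-dimethyl-6-methylidenedecahydronaphthalene-1-carboxylate (methyl isocupressate) | C=C1CC[C@@H]2[C@](C)(CCC[C@]2(C)C(=O)OC)[C@H]1CC/C(C)=C/CO | intermediate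
29 | hexadecanoyl chloride (palmitoyl chloride) | CCCCCCCCCCCCCCCC(Cl)=O | starting material
30 | methyl (1S,4aR,5S,8aR)-5-[(3E)-5-(hexadecanoyloxy)-3-methylpent-3-en-1-yl]-1,4a-dimethyl-6-methylidenedecahydronaphthalene-1-carboxylate | C=C1CC[C@@H]2[C@](C)(CCC[C@]2(C)C(=O)OC)[C@H]1CC/C(C)=C/COC(=O)CCCCCCCCCCCCCCC | target

**Totals**
Total step count: 13. Longest linear sequence: 13 steps (from 1).

**Steps most likely to fail**

Step 5. Risk: the 1,2-hydride shift from C19 may outrun the ring-bond shift and give the cycloheptanone, or a long-lived C4 cation may erode the stereospecificity. The fallback sets out from 9 and comes back at 15; it uses the opposite alkene face and an anionic ring contraction.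
- 9 is epoxidised directly with m-CPBA, which should attack the α face, to (4aR,5S,6R,9aS)-5,6-epoxy-5,9a-dimethyldecahydro-1H-benzo[7]annulen-1-one F1.
- Anhydrous HCl opens it at the tertiary carbon with inversion to (4aR,5R,6R,9aS)-5-chloro-6-hydroxy-5,9a-dimethyldecahydro-1H-benzo[7]annulen-1-one F2.
- Dess–Martin oxidation gives (4aR,5R,9aS)-5-chloro-5,9a-dimethyloctahydro-1H-benzo[7]annulene-1,6(2H)-dione F3.
- Favorskii rearrangement (NaOMe, Et2O) contracts the ring and gives 15 directly with the same C4 configuration: the C3 enolate displaces the 4β-chloride with inversion to the cyclopropanone, and methoxide opens it toward the less substituted carbanion.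

Step 10. Risk: hydride transfer to the wrong allyl terminus (Δ8 tetrasubstituted alkene) or to the β face, or diene formation by β-hydride elimination. The fallback sets out from 17 and comes back at 23; it replaces the metal hydride by a pericyclic hydrogen transfer.
- Organocerium addition of 20 to 17 with aqueous work-up gives methyl (1S,4aS,5S,8aR)-5-hydroxy-1,4a-dimethyl-6-methylidene-5-[4-(trimethylsilyl)but-3-yn-1-yl]decahydronaphthalene-1-carboxylate F4.
- Rhenium-oxo-catalysed 1,3-transposition (Ph3SiOReO3, Et2O, 0 °C) moves the hydroxyl to C17 and gives methyl (1S,4aS,8aR)-6-(hydroxymethyl)-1,4a-dimethyl-5-[4-(trimethylsilyl)but-3-yn-1-yl]-1,2,3,4,4a,7,8,8a-octahydronaphthalene-1-carboxylate F5.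
- Mitsunobu displacement with 2-nitrobenzenesulfonylhydrazide (PPh3, DEAD, THF, −30 °C) gives methyl (1S,4aS,8aR)-1,4a-dimethyl-6-{[1-(2-nitrobenzenesulfonyl)hydrazinyl]methyl}-5-[4-(trimethylsilyl)but-3-yn-1-yl]-1,2,3,4,4a,7,8,8a-octahydronaphthalene-1-carboxylate F6.
- On warming, F6 loses the sulfinic acid to methyl (1S,4aS,8aR)-6-(diazenylmethyl)-1,4a-dimethyl-5-[4-(trimethylsilyl)but-3-yn-1-yl]-1,2,3,4,4a,7,8,8a-octahydronaphthalene-1-carboxylate F7.
- Retro-ene loss of N2 from F7 transfers hydrogen to C9 on the less hindered α face and moves the double bond to C8=C17, which gives 23.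

Step 2. Risk: slow C-alkylation of the hindered tetrasubstituted enolate by an unactivated primary iodide, with proton transfer and O-alkylation competing. The fallback sets out from 5 and comes back at 8; it builds the quaternary centre with a π-allyl electrophile and then extends the chain.
- Palladium-catalysed Tsuji allylation of 5 with allyl methyl carbonate (Pd2(dba)3, dppe, THF), again anti to the isopropenyl group, gives (2S,3S)-2-methyl-2-(prop-2-en-1-yl)-3-(prop-1-en-2-yl)cyclohexan-1-one F8.
- Linear-selective rhodium-catalysed hydroformylation of the monosubstituted alkene (Rh(acac)(CO)2, Xantphos, CO/H2) gives 4-[(1S,6S)-1-methyl-2-oxo-6-(prop-1-en-2-yl)cyclohexyl]butanal F9.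
- Wittig methylenation of the aldehyde (Ph3P=CH2, THF, −78 °C) gives 8.

**Further compounds**
F1 | step 5 | (4aR,5S,6R,9aS)-5,6-epoxy-5,9a-dimethyldecahydro-1H-benzo[7]annulen-1-one (α-epoxide) | O=C1CCC[C@H]2[C@]3(C)O[C@@H]3CCC[C@]12C
F2 | step 5 | (4aR,5R,6R,9aS)-5-chloro-6-hydroxy-5,9a-dimethyldecahydro-1H-benzo[7]annulen-1-one | O=C1CCC[C@H]2[C@@](C)(Cl)[C@H](O)CCC[C@]12C
F3 | step 5 | (4aR,5R,9aS)-5-chloro-5,9a-dimethyloctahydro-1H-benzo[7]annulene-1,6(2H)-dione | O=C1CCC[C@H]2[C@@](C)(Cl)C(=O)CCC[C@]12C
F4 | step 10 | methyl (1S,4aS,5S,8aR)-5-hydroxy-1,4a-dimethyl-6-methylidene-5-[4-(trimethylsilyl)but-3-yn-1-yl]decahydronaphthalene-1-carboxylate | C=C1CC[C@@H]2[C@](C)(CCC[C@]2(C)C(=O)OC)[C@]1(O)CCC#C[Si](C)(C)C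
F5 | step 10 | methyl (1S,4aS,8aR)-6-(hydroxymethyl)-1,4a-dimethyl-5-[4-(trimethylsilyl)but-3-yn-1-yl]-1,2,3,4,4a,7,8,8a-octahydronaphthalene-1-carboxylate | OCC1CC[C@@H]2[C@](C)(CCC[C@]2(C)C(=O)OC)C=1CCC#C[Si](C)(C)C
F6 | step 10 | methyl (1S,4aS,8aR)-1,4a-dimethyl-6-{[1-(2-nitrobenzenesulfonyl)hydrazinyl]methyl}-5-[4-(trimethylsilyl)but-3-yn-1-yl]-1,2,3,4,4a,7,8,8a-octahydronaphthalene-1-carboxylate | NN(CC1CC[C@@H]2[C@](C)(CCC[C@]2(C)C(=O)OC)C=1CCC#C[Si](C)(C)C)S(=O)(=O)c1ccccc1[N+](=O)[O-]
F7 | step 10 | methyl (1S,4aS,8aR)-6-(diazenylmethyl)-1,4a-dimethyl-5-[4-(trimethylsilyl)but-3-yn-1-yl]-1,2,3,4,4a,7,8,8a-octahydronaphthalene-1-carboxylate | N=NCC1CC[C@@H]2[C@](C)(CCC[C@]2(C)C(=O)OC)C=1CCC#C[Si](C)(C)C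
F8 | step 2 | (2S,3S)-2-methyl-2-(prop-2-en-1-yl)-3-(prop-1-en-2-yl)cyclohexan-1-one | O=C1CCC[C@@H](C(C)=C)[C@]1(C)CC=C
F9 | step 2 | 4-[(1S,6S)-1-methyl-2-oxo-6-(prop-1-en-2-yl)cyclohexyl]butanal | O=C1CCC[C@@H](C(C)=C)[C@]1(C)CCCC=O
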